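Rings: A = 3-hydroxyphenyl, B = para-phenylene, C = 3-aryloxy-4-hydroxyphenyl, D = 2,5-dihydroxyphenyl. All four phenols travel as methyl ethers and are freed last with BBr3.
Key disconnection: the A–B bridge is cut at the ArCH2–C(=O)Ar level. The enediolate of (3-methoxyphenyl)acetic acid undergoes crossed Claisen condensation with the three-ring methyl benzoate B–O–C–D, CO2 is lost, and C=O is reduced to CH2.
Diaryl ether B–O–C: SNAr of the C–D phenol on methyl 4-fluorobenzoate. The ester first activates the fluoride and then serves as the Claisen acceptor.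
C–D bridge: the same Claisen/decarboxylation joins (2,5-dimethoxyphenyl)acetic acid and O-benzyl methyl isovanillate. One hydrogenolysis then removes both C=O and benzyl.
No ring is formed. All four benzene rings are bought and joined in the order D + C, then B, then A.

Assumption: the SMILES holds no stereocentre and no double-bond geometry, so the target is achiral and no enantioselective step is needed. Stereocentres in transient intermediates are racemic and are erased.

Step 1
Reactants: 1 methyl 3-hydroxy-4-methoxybenzoate (methyl isovanillate); 2 benzyl bromide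
Product: 3 methyl 3-(benzyloxy)-4-methoxybenzoate
Conditions: K2CO3 (1.5 equiv), 2 (1.1 equiv), DMF, 60 °C, 4 h
Reagents that add atoms: benzyl bromide, BrCc1ccccc1
Why: Williamson ether synthesis, in which the phenoxide made by K2CO3 displaces bromide from the primary benzylic halide (SN2) and so masks the acidic OH that would quench the enediolate of step 2, with no stereocentre made.

Step 2
Reactants: 3 methyl 3-(benzyloxy)-4-methoxybenzoate; 4 (2,5-dimethoxyphenyl)acetic acid
Product: 7 1-[3-(benzyloxy)-4-methoxyphenyl]-2-(2,5-dimethoxyphenyl)ethan-1-one, via ring D dilithium enediolate 5 (not isolated), via ring C/D beta-keto acid 6 (not isolated)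
Conditions: 4 (2.1 equiv), LiN(iPr)2 (LDA, 4.3 equiv), THF, 0 °C, 1 h; then 3, 0 °C to rt, 6 h; then 2 M HCl, 40 °C, 1 h
Reagents that add atoms: none
Why: Crossed Claisen condensation in which the enediolate cannot self-condense (a carboxylate is no acyl donor) and benzoate 3 cannot enolise, so only the cross product forms, its enolate shields the new ketone from a second addition, and acidification gives beta-keto acid 6 (one transient racemic stereocentre) that loses CO2 on gentle warming to leave an achiral ketone.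

Step 3
Reactants: 7 1-[3-(benzyloxy)-4-methoxyphenyl]-2-(2,5-dimethoxyphenyl)ethan-1-one
Product: 10 5-[2-(2,5-dimethoxyphenyl)ethyl]-2-methoxyphenol, via phenolic ketone 8 (not isolated), via benzylic carbinol 9 (not isolated)
Conditions: H2 (4 bar), 10% Pd/C, AcOH, cat. H2SO4, 45 °C, 16 h
Reagents that add atoms: none
Why: Catalytic hydrogenolysis, in which Pd/C first cleaves the O-benzyl ether, then reduces the para-methoxy-activated aryl ketone to the carbinol (racemic, transient), whose acid-activated benzylic C–O bond is hydrogenolysed to CH2 while methyl ethers and arene rings are untouched.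

Step 4
Reactants: 10 5-[2-(2,5-dimethoxyphenyl)ethyl]-2-methoxyphenol; 11 methyl 4-fluorobenzoate
Product: 12 methyl 4-{5-[2-(2,5-dimethoxyphenyl)ethyl]-2-methoxyphenoxy}benzoate
Conditions: 11 (1.3 equiv), Cs2CO3 (1.5 equiv), dry DMSO, 120 °C, 16 h, N2
Reagents that add atoms: none
Why: Nucleophilic aromatic substitution (SNAr, addition–elimination), in which the caesium phenoxide adds para to the ester that stabilises the Meisenheimer anion and fluoride leaves, 10 holding no other nucleophilic or base-sensitive site.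

Step 5
Reactants: 12 methyl 4-{5-[2-(2,5-dimethoxyphenyl)ethyl]-2-methoxyphenoxy}benzoate; 13 (3-methoxyphenyl)acetic acid
Product: 16 1-(4-{5-[2-(2,5-dimethoxyphenyl)ethyl]-2-methoxyphenoxy}phenyl)-2-(3-methoxyphenyl)ethan-1-one, via ring A dilithium enediolate 14 (not isolated), via four-ring beta-keto acid 15 (not isolated)
Conditions: 13 (2.1 equiv), LiN(iPr)2 (LDA, 4.3 equiv), THF, 0 °C, 1 h; then 12, 0 °C to rt (40 °C if slow), 8 h; then 2 M HCl, 40 °C, 1 h
Reagents that add atoms: none
Why: Crossed Claisen condensation as the key fragment union, in which the cheap enediolate used in excess acylates on carbon with the non-enolisable benzoate 12, the product rests as its enolate until the quench, and beta-keto acid 15 (one transient racemic stereocentre) decarboxylates to the achiral deoxybenzoin, aryl ethers being inert to amide base and dilute acid.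

Step 6
Reactants: 16 1-(4-{5-[2-(2,5-dimethoxyphenyl)ethyl]-2-methoxyphenoxy}phenyl)-2-(3-methoxyphenyl)ethan-1-one
Product: 18 4-[2-(2,5-dimethoxyphenyl)ethyl]-1-methoxy-2-{4-[2-(3-methoxyphenyl)ethyl]phenoxy}benzene, via diaryl carbinol 17 (not isolated)
Conditions: Et3SiH (4 equiv), CF3CO2H–CH2Cl2 (1:1), 0 °C to rt, 16 h
Reagents that add atoms: none
Why: Ionic hydrogenation, in which the acid protonates the ketone, Et3SiH delivers hydride to give the carbinol (racemic, transient), and this ionises to a cation stabilised by the para-aryloxy group and takes a second hydride, aryl ethers being inert to both reagents.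

Step 7
Reactants: 18 4-[2-(2,5-dimethoxyphenyl)ethyl]-1-methoxy-2-{4-[2-(3-methoxyphenyl)ethyl]phenoxy}benzene
Product: 20 2-[2-(4-hydroxy-3-{4-[2-(3-hydroxyphenyl)ethyl]phenoxy}phenyl)ethyl]benzene-1,4-diol (target), via tetrakis(dibromoboryl) ether 19 (not isolated)
Conditions: BBr3 (8 equiv), CH2Cl2, -78 °C to rt, 12 h; then ice-water under Ar, EtOAc extraction, wash with aq. Na2S2O4
Reagents that add atoms: none
Why: Lewis-acid ether cleavage, in which BBr3 binds each methoxy oxygen and bromide attacks the methyl carbon (SN2), the diaryl ether survives because it offers no sp3 carbon, and hydrolysis of the aryl borates frees the four phenols, with air excluded to protect the hydroquinone ring.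

Compound list
1 | methyl 3-hydroxy-4-methoxybenzoate | COC(=O)c1ccc(OC)c(O)c1 | starting material
2 | benzyl bromide | BrCc1ccccc1 | starting material
3 | methyl 3-(benzyloxy)-4-methoxybenzoate | COC(=O)c1ccc(OC)c(OCc2ccccc2)c1 | intermediate
4 | (2,5-dimethoxyphenyl)acetic acid | COc1ccc(OC)c(CC(=O)O)c1 | starting material
5 | dilithium 2-(2,5-dimethoxyphenyl)ethene-1,1-diolate | [Li+].[Li+].COc1ccc(OC)c(C=C([O-])[O-])c1 | intermediate
6 | 3-[3-(benzyloxy)-4-methoxyphenyl]-2-(2,5-dimethoxyphenyl)-3-oxopropanoic acid (racemic) | COc1ccc(OC)c(C(C(=O)O)C(=O)c2ccc(OC)c(OCc3ccccc3)c2)c1 | intermediate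
7 | 1-[3-(benzyloxy)-4-methoxyphenyl]-2-(2,5-dimethoxyphenyl)ethan-1-one | COc1ccc(OC)c(CC(=O)c2ccc(OC)c(OCc3ccccc3)c2)c1 | intermediate
8 | 2-(2,5-dimethoxyphenyl)-1-(3-hydroxy-4-methoxyphenyl)ethan-1-one | COc1ccc(OC)c(CC(=O)c2ccc(OC)c(O)c2)c1 | intermediate
9 | 5-[2-(2,5-dimethoxyphenyl)-1-hydroxyethyl]-2-methoxyphenol (racemic) | COc1ccc(OC)c(CC(O)c2ccc(OC)c(O)c2)c1 | intermediate
10 | 5-[2-(2,5-dimethoxyphenyl)ethyl]-2-methoxyphenol | COc1ccc(OC)c(CCc2ccc(OC)c(O)c2)c1 | intermediate
11 | methyl 4-fluorobenzoate | COC(=O)c1ccc(F)cc1 | starting material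
12 | methyl 4-{5-[2-(2,5-dimethoxyphenyl)ethyl]-2-methoxyphenoxy}benzoate | COC(=O)c1ccc(Oc2cc(CCc3cc(OC)ccc3OC)ccc2OC)cc1 | intermediate
13 | (3-methoxyphenyl)acetic acid | COc1cccc(CC(=O)O)c1 | starting material
14 | dilithium 2-(3-methoxyphenyl)ethene-1,1-diolate | [Li+].[Li+].COc1cccc(C=C([O-])[O-])c1 | intermediate
15 | 3-(4-{5-[2-(2,5-dimethoxyphenyl)ethyl]-2-methoxyphenoxy}phenyl)-2-(3-methoxyphenyl)-3-oxopropanoic acid (racemic) | COc1cccc(C(C(=O)O)C(=O)c2ccc(Oc3cc(CCc4cc(OC)ccc4OC)ccc3OC)cc2)c1 | intermediate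
16 | 1-(4-{5-[2-(2,5-dimethoxyphenyl)ethyl]-2-methoxyphenoxy}phenyl)-2-(3-methoxyphenyl)ethan-1-one | COc1cccc(CC(=O)c2ccc(Oc3cc(CCc4cc(OC)ccc4OC)ccc3OC)cc2)c1 | intermediate
17 | 1-(4-{5-[2-(2,5-dimethoxyphenyl)ethyl]-2-methoxyphenoxy}phenyl)-2-(3-methoxyphenyl)ethan-1-ol (racemic) | COc1cccc(CC(O)c2ccc(Oc3cc(CCc4cc(OC)ccc4OC)ccc3OC)cc2)c1 | intermediate
18 | 4-[2-(2,5-dimethoxyphenyl)ethyl]-1-methoxy-2-{4-[2-(3-methoxyphenyl)ethyl]phenoxy}benzene | COc1cccc(CCc2ccc(Oc3cc(CCc4cc(OC)ccc4OC)ccc3OC)cc2)c1 | intermediate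
19 | tetrakis(dibromoboryl) ether of 20 | BrB(Br)Oc1cccc(CCc2ccc(Oc3cc(CCc4cc(OB(Br)Br)ccc4OB(Br)Br)ccc3OB(Br)Br)cc2)c1 | intermediate
20 | 2-[2-(4-hydroxy-3-{4-[2-(3-hydroxyphenyl)ethyl]phenoxy}phenyl)ethyl]benzene-1,4-diol | Oc1cccc(CCc2ccc(Oc3cc(CCc4cc(O)ccc4O)ccc3O)cc2)c1 | target

Total step count: 7
Longest linear sequence: 7 steps (1 → 3 → 7 → 10 → 12 → 16 → 18 → 20)

Steps most likely to fail

Risk 1, step 5. Benzoate 12 is electron-rich and bulky, so it is a sluggish acyl acceptor, and the enediolate may act only as a base.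
- This fallback sets out from phenol 10 and comes back at 18. It replaces the Claisen union with an aldol-type condensation on an aldehyde.
- SNAr of 10 on 4-fluorobenzaldehyde (K2CO3, DMF, 110 °C) gives 4-{5-[2-(2,5-dimethoxyphenyl)ethyl]-2-methoxyphenoxy}benzaldehyde F1.
- Perkin condensation of this aldehyde with acid 13 (Ac2O, Et3N, 120 °C) gives (E)-3-(4-{5-[2-(2,5-dimethoxyphenyl)ethyl]-2-methoxyphenoxy}phenyl)-2-(3-methoxyphenyl)prop-2-enoic acid F2.
- Cu powder in quinoline at 210 °C removes CO2 to give 4-[2-(2,5-dimethoxyphenyl)ethyl]-1-methoxy-2-{4-[(Z)-2-(3-methoxyphenyl)ethenyl]phenoxy}benzene F3. Its alkene geometry does not matter.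
- H2 (1 bar) over 10% Pd/C in EtOAc then gives 18.

Risk 2, step 4. An ester is only a moderate SNAr activator. At 120 °C the phenoxide can also demethylate the ester, and traces of water can saponify it.
- This fallback sets out from 10 and comes back at 12. It uses a nitrile as the stronger activating group and builds the ester afterwards.
- 10 and 4-fluorobenzonitrile (K2CO3, DMF, 100 °C) give 4-{5-[2-(2,5-dimethoxyphenyl)ethyl]-2-methoxyphenoxy}benzonitrile F4.
- KOH in ethylene glycol–water at 130 °C, followed by HCl, gives 4-{5-[2-(2,5-dimethoxyphenyl)ethyl]-2-methoxyphenoxy}benzoic acid F5.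
- Fischer esterification (MeOH, cat. H2SO4, reflux) gives 12.

Risk 3, step 3. The one-pot hydrogenolysis may stall at carbinol 9, or the benzylic cation may be intercepted by the neighbouring ortho-methoxy group.
- This fallback sets out from 7 and comes back at 10. It removes the oxygen by elimination, so the hydrogenation can run under neutral conditions.
- NaBH4 in MeOH–THF at 0 °C gives racemic 1-[3-(benzyloxy)-4-methoxyphenyl]-2-(2,5-dimethoxyphenyl)ethan-1-ol F6.
- Cat. p-TsOH in refluxing toluene with a Dean–Stark trap gives 2-(benzyloxy)-4-[(E)-2-(2,5-dimethoxyphenyl)ethenyl]-1-methoxybenzene F7.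
- H2 (1 bar) over 10% Pd/C in EtOAc–MeOH at rt saturates the alkene and cleaves the benzyl ether to give 10.

Further compounds
F1 | step 5 | 4-{5-[2-(2,5-dimethoxyphenyl)ethyl]-2-methoxyphenoxy}benzaldehyde | O=Cc1ccc(Oc2cc(CCc3cc(OC)ccc3OC)ccc2OC)cc1
F2 | step 5 | (E)-3-(4-{5-[2-(2,5-dimethoxyphenyl)ethyl]-2-methoxyphenoxy}phenyl)-2-(3-methoxyphenyl)prop-2-enoic acid | OC(=O)/C(c1cccc(OC)c1)=C/c1ccc(Oc2cc(CCc3cc(OC)ccc3OC)ccc2OC)cc1
F3 | step 5 | 4-[2-(2,5-dimethoxyphenyl)ethyl]-1-methoxy-2-{4-[(Z)-2-(3-methoxyphenyl)ethenyl]phenoxy}benzene | COc1cccc(/C=C\c2ccc(Oc3cc(CCc4cc(OC)ccc4OC)ccc3OC)cc2)c1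
F4 | step 4 | 4-{5-[2-(2,5-dimethoxyphenyl)ethyl]-2-methoxyphenoxy}benzonitrile | N#Cc1ccc(Oc2cc(CCc3cc(OC)ccc3OC)ccc2OC)cc1
F5 | step 4 | 4-{5-[2-(2,5-dimethoxyphenyl)ethyl]-2-methoxyphenoxy}benzoic acid | OC(=O)c1ccc(Oc2cc(CCc3cc(OC)ccc3OC)ccc2OC)cc1
F6 | step 3 | 1-[3-(benzyloxy)-4-methoxyphenyl]-2-(2,5-dimethoxyphenyl)ethan-1-ol (racemic) | COc1ccc(OC)c(CC(O)c2ccc(OC)c(OCc3ccccc3)c2)c1
F7 | step 3 | 2-(benzyloxy)-4-[(E)-2-(2,5-dimethoxyphenyl)ethenyl]-1-methoxybenzene | COc1ccc(OC)c(/C=C/c2ccc(OC)c(OCc3ccccc3)c2)c1
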